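The numbers of this flask come from no measurement; what happens was integrated by code.

The trap in this flask is the step from isomer of the product B back to starting material. Written with one rate constant, it looks like a one-way leg of a steady flow round the ring, but its equilibrium constant is the inverse product of the other constants on the ring, so it has a way back and the constants multiply to one round the ring.

    starting material ⇌ target (K1 = 8.0, k1 = 0.0030 s⁻¹)
    target ⇌ isomer of the product A (K2 = 1.1, k2 = 0.0019 s⁻¹)
    isomer of the product A ⇌ isomer of the product B (K3 = 0.084, k3 = 0.011 s⁻¹)
    isomer of the product B ⇌ starting material (k4 = 0.0088 s⁻¹)
    target ⇌ isomer of the product C (K5 = 0.60, k5 = 0.0055 s⁻¹)
    starting material + protic impurity → quenched substrate (k6 = 32 L mol⁻¹ s⁻¹)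

starting material 0.084 M; protic impurity 1.68 mM; time 30 h

1. at 30 h, what has stopped the reaction, if anything has (forward and back rates have come level / all of the starting material has reacted / it is still moving)
2. target at 30 h, in percent of the starting material charged
3. isomer of the product A at 30 h, in percent of the starting material charged
4. isomer of the product C at 30 h, in percent of the starting material charged

- the reaction counts as stopped when no species that holds the starting material changes by six tenths of a point or more over the second half of the time
- run time (flask): 30 h

We climb the times from the shortest up and treat each rung as done once it is passed. The protic impurity is the limiting reagent of the quench, its charge being far below that of starting material. The quench therefore removes 2.00% of the charge and leaves 98.0% to the ring, while at the start the step to target uses starting material more slowly than the quench, at 0.056 of its rate.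

| Rung in this flask | Time |
|---|---|
| protic impurity consumed, pseudo-first-order, half-life at the start | 0.258 s |
| isomer of the product B with starting material, relaxation half-life | 0.755 min |
| target to isomer of the product C, forward half-life, way back not counted | 2.1 min |
| target with isomer of the product A, relaxation half-life | 3.18 min |
| starting material with target, relaxation half-life | 3.42 min |

Even the last rung is short against the 30 h of the run, so we expect forward and back rates to stand level by then. Each species then has a weight against starting material counted as one: target 8.0, isomer of the product A 8.80, isomer of the product B 0.739, isomer of the product C 4.80. The sum of these weights is the pool weight, 23.3, and a species holds its weight over the pool weight, times what the quench left. We reckon target 33.6%, isomer of the product A 37.0% and isomer of the product C 20.2%.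

The forecast says forward and back rates have come level, with target 35.6%, isomer of the product A 28% and isomer of the product C 21.4%, on the ground that “I took the stationary state as a steady flow around the cycle rather than true equilibrium”. It stands 9 percentage points below our reckoning on isomer of the product A and 2 points above it on target.

The simulation gives forward and back rates have come level, with target 33.6%, isomer of the product A 37.0% and isomer of the product C 20.2%. In this flask isomer of the product A reads 37.0% at 3.00 h and 37.0% at 300 h. The neighbour charged with 0.14 M of starting material keeps the same impurity, so the quench leaves 98.8%, and the pool weight of 23.3 gives target 33.9% and isomer of the product A 37.3%. That neighbour reads 33.9% and 37.3%, with quenched substrate at 1.20%.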